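Readings and results are simulated for substances that don't exist; scatter was added.

Decide the split between the two products before you decide the run time, for a flask in which a single-handed catalyst works on a racemate.

| flask | left-handed substrate | right-handed substrate | gas | catalyst | remark | time |
|---|---|---|---|---|---|---|
| gamma | 10 mM | 10 mM | 0.76 mM (held) | 0.36 mM | run made earlier |  |
| beta | 40 mM | 40 mM | 0.76 mM (held) | 0.36 mM | run made earlier |  |
| flask | 20 mM | 20 mM | 0.76 mM (held) | 0.36 mM |  | 4.0 h |

| run | time / h | left-handed product / % | right-handed product / % |
|---|---|---|---|
| gamma | 0.833 | 2 | 3 |
| gamma | 1.50 | 4 | 2 |
| gamma | 2.50 | 7 | 3 |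
| gamma | 3.00 | 11 | 6 |
| gamma | 4.00 | 15 | 7 |
| gamma | 5.00 | 19 | 8 |
| beta | 0.333 | 1 | 0 |
| beta | 1.00 | 0 | 5 |
| beta | 1.50 | 4 | 0 |
| beta | 2.50 | 2 | 4 |
| beta | 4.00 | 10 | 4 |
| beta | 5.00 | 11 | 5 |

(scatter of a reading: 1.5 percentage points)

* left-handed product present at 4.0 h, in percent of the left-handed substrate and right-handed substrate together charged
* right-handed product present at 4.0 h, in percent of the left-handed substrate and right-handed substrate together charged
* right-handed substrate present at 4.0 h, in percent of the left-handed substrate and right-handed substrate together charged

- catalyst is single-handed; left-handed substrate and right-handed substrate are mirror images of each other, charged as a racemate, each of them at the stated concentration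
- what was read earlier has a scatter of 1.5 percentage points, one standard deviation
- at the start none of the gas is in solution

Suppose each substrate goes to its own product at a rate proportional to its own concentration, c, times a factor shared by both. Dividing one rate by the other removes that factor, and the integral in closed form leaves a constant. The readings at 5.00 h in gamma and beta, averaged, put it at 2.55, with their scatter. Call it s, the selectivity factor: ln of the fraction of left-handed substrate left over ln of the fraction of right-handed substrate left.

The flask's 20 mM is twice gamma's and half beta's, so I take the geometric mean of the two runs' fractions of left-handed substrate left at 4.00 h, 74.8%. My reckoning therefore gives 12.6% left-handed product in the flask, and s then gives 44.6% right-handed substrate and 5.40% right-handed product.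

The forecast, resting on “saturation kinetics on the catalyst”, differs slightly from mine, with 12% left-handed product, 5% right-handed product and 45% right-handed substrate.

The flask gives 10.2% left-handed product, 4.64% right-handed product and 45.4% right-handed substrate.

    reagent + catalyst + left-handed substrate → catalyst + left-handed product (k = 10600 M⁻² min⁻¹)
    reagent + catalyst + right-handed substrate → catalyst + right-handed product (k = 4500 M⁻² min⁻¹)
    reagent ⇌ dormant form (K = 69.8, k = 0.00465 min⁻¹)
    gas ⇌ reagent, rate k4*(csat - [reagent]) (kL = 0.0532 min⁻¹)
    reagent → decomposition product (k = 3.09 × 10⁻⁶ min⁻¹)

In this flask at 4.00 h, the left-handed step uses reagent 2.1 times as fast as the right-handed step, although left-handed substrate, at 39.8%, stands lower than right-handed substrate at 45.4%. At that time in this flask the half-life of left-handed substrate by its step is 11 h, longer than the 4.0 h run, and 80% of its charge remains. Read the same flask at 10 h: 53% of the left-handed charge remains, s gives 39.0% right-handed substrate, and the flask holds 38.1%.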